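Follow the second nucleophile through these flasks, and count each amount as a fraction of a charge.

| setting | north-east | larch | birch |
|---|---|---|---|
| substrate | 0.035 M | 0.070 M | 0.070 M |
| first nucleophile | 0.0735 M | 0.0735 M | 0.0735 M |
| second nucleophile | 0.126 M | 0.126 M | 0.126 M |
| temperature | 25 °C | 25 °C | 45 °C |
| remark | run made earlier |  |  |
| time |  | 3.0 h | 3.0 h |

north-east run (percent of the substrate charged)

| time / min | substrate / % | target / % | intermediate / % | solvolysis product / % | other capture product / % |
|---|---|---|---|---|---|
| 2.00 | 76.5 | 0 | 0.2 | 7.9 | 15.1 |
| 6.00 | 46.1 | 0 | 1.1 | 19.2 | 33.0 |
| 10.0 | 26.8 | 0.6 | 0 | 26.2 | 44.2 |
| 15.0 | 14.0 | 0 | 0 | 31.6 | 53.5 |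
| 20.0 | 8.6 | 0.4 | 0.7 | 34.1 | 57.9 |
| 30.0 | 1.6 | 0 | 0 | 37.0 | 61.2 |
| 40.0 | 0.5 | 0.5 | 0 | 36.7 | 62.1 |

(each reading ± 0.5 percentage points)

1. which of these there is most of at the end, counted by the substrate in it, larch (other capture product / intermediate / substrate / solvolysis product)
2. which of these there is most of at the end, counted by the substrate in it, birch (other capture product / intermediate / substrate / solvolysis product)
3. the largest of these amounts at the end, in percent of the substrate charged, larch
4. the largest of these amounts at the end, in percent of the substrate charged, birch

- the earlier runs do not show what temperature does; that part of a forecast is a guess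

Begin with the clock. The north-east substrate falls to 46.1% by 6.00 min, which, taken as first order, gives a rate constant of 0.129 /min and a half-life of 5.37 min, far shorter than the 3.0 h allowed. So expect larch to run for about 33.5 such half-lives, and ask how its substrate divides. In the north-east run target and intermediate never read above 1.1%, so count two products.

Now compare their rates at one moment. At 2.00 min the north-east run reads other capture product over solvolysis product as 1.91, and held steady that ratio would give other capture product 65.7%. But the readings drift: between 10.0 min and 30.0 min the gains of the two products in the north-east run stand in the ratio 1.57.

So suppose that capture follows f, the fraction of second nucleophile left, while solvolysis does not. Let n be the second nucleophile charged per substrate, with q and x the shares of the substrate charge in other capture product and solvolysis product. Then f falls by q over n, and the logarithm of the reciprocal of f grows with x at slope C over n. The last north-east reading has n at 3.60 and f at 82.8%, so C reads 1.86. This is the opening capture ratio: capture rate over solvolysis rate at the full charge of second nucleophile, a selectivity factor for that charge. Though reckoned from the last reading, it lies near the early ratio.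

Carry C to larch, which has the same second nucleophile concentration and temperature, with n at 1.80. Unchanged, C gives q as 65.0%. Object that this leaves f at 63.9%, so the ratio must sink. Averaging its opening and closing values gives 1.52, and my q becomes 60.3%. Test it: the rule then requires x of 39.6%, which completes the charge. For birch, equal shares need C of 1.17, and the runs do not show whether heating reaches that.

The forecast names other capture product at 60.5% for larch and other capture product at 57% for birch, holding that “Solvolysis probably gains modestly”.

Larch gives other capture product at 59.6%; birch gives solvolysis product at 53.4%, against 45.8% other capture product, so the forecast's name for birch parts from the flask.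

second nucleophile + intermediate → other capture product (k = 260 /M/min, Ea = 49.0 kJ/mol); intermediate → decomposed reagent (k = 0.260 /min, Ea = 75.0 kJ/mol); substrate → intermediate (k = 0.130 /min, Ea = 91.0 kJ/mol); intermediate → solvolysis product (k = 18.0 /min, Ea = 73.0 kJ/mol); first nucleophile + intermediate ⇌ target (K = 6.20 /M, k = 140 /M/min, Ea = 48.0 kJ/mol, ΔH = −39.0 kJ/mol); (constants at 25 °C) From these shares C is 1.82 in larch and 0.990 in birch, below the equal-share value. The larch neighbour that holds 0.076 M of second nucleophile ends at 45.5% other capture product, which gives C of 1.10, near the 1.12 that the north-east C becomes when scaled to that concentration. Larch has come to rest: its substrate has had 33.8 half-lives of its passing into intermediate, 0% of the charge remains, and continuing to 30.0 h changes its other capture product by 0 percentage points.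

(All runs stem from a simulated flask on assumed constants; the scatter is artificial.)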